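Compound numbers are those of the route below: 1, 4 and 8 are the starting materials, 7 and 9 are the precursor and product of the key step, and 13 is the target.

## The problem

Target 13 is a 2-aryl-3-hydroxymethyl-2,3-dihydrobenzofuran. Benzo ring A (C3a, C4–C7, C7a) is fused to oxygen ring B (O1, C2, C3); ring C, a 4-hydroxy-3,5-dimethoxyphenyl group, sits on C2; C3 carries the one-carbon arm C9–OH, C5 a 3-hydroxypropyl chain and C7 a methoxy group. There are two stereocentres, C2 (S) and C3 (R), trans to each other, and they are not of equal standing. C2 is benzylic, bound to O1 and conjugated with the para oxygen of ring C, so it ionises easily and then settles trans to the C3 substituent: C3 can control C2, but C2 cannot be used to control C3. C3 is a tertiary carbon between ring A, C9 and C2 with no such handle, and it has to be made enantioselectively. The groups that dislike rough treatment are the electron-rich free phenol of ring C (oxidation, quinone methide formation), the benzylic C2–O1 ether (acid ionisation, hydrogenolysis) and the two electron-rich arenes (electrophilic attack); the two primary alcohols need not be told apart. The feature that invites a short solution is the 1,3-dioxygen pattern O1–C2–C3–C9–O: one oxygenated carbon on C3 next to an oxygen on C2 is the imprint of a formaldehyde Prins addition across a C2=C3 double bond, that is, across an (E)-stilbene joining rings A and C.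

## Retrosynthesis

**Phenol protection, 13 from 12.** The O–benzyl bond at the ring C phenol is cut first. An ether is needed here rather than an ester, because this oxygen must stay a strong donor in the key step, and it must survive hydride and aqueous acid. The benzyl ether 12 is no simpler in skeleton, but it removes the oxidation-prone phenol from every earlier step. The forward hydrogenolysis has to spare the cyclic benzylic C2–O1 ether.

**Ring B, 12 from 10 through 11.** The O1–C2 bond is cut. Cutting O1–C7a (aryl ether formation) or C3–C3a would require both stereocentres to be correct beforehand. Cutting at C2 uses the lability of this carbon: a C2 cation captured by the ring A phenol closes ring B under control of C3. The precursor 10 holds the C2 oxygen and the C9 oxygen together in a 1,3-dioxane, so only C3 needs to be defined in it. The forward step must ionise only the benzylic acetal C–O bond, close the five-membered ring trans, release formaldehyde from hemiformal 11, and leave C3 untouched.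

**Ester removal, 10 from 9.** The two acyl C–O bonds are cut. The ring A phenol must be an ester in the key step (poor donor, no free OH) and the chain alcohol must be capped so that it cannot form formals. Using pivalates for both lets one reagent install them and one hydride reduction remove them.

**Prins disconnection, 9 from 7 and 8.** The C3–C9 bond and the C2–O bond are cut, together with the acetal C–O bonds. The neighbouring cut, C2–C3 (aldol), needs an arylacetic acid, an auxiliary and a redox adjustment at C9. The Prins cut makes C3 from a flat alkene and brings C9 in at the alcohol oxidation level. The precursor 7 is an achiral (E)-stilbene with no stereocentre, and 8 is paraformaldehyde, from which two formaldehyde units are taken up: one becomes C9 and the other the acetal carbon of the temporary ring. The forward reaction must deliver the new carbon to C3 and the oxygen to C2, and must choose one face of the alkene; the C2 configuration of 9 is expendable.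

**Stilbene assembly, 7 from 3 and 6.** The aryl–vinyl bond C3a–C3 is cut (Mizoroki–Heck). Cutting the C2=C3 double bond instead (olefination) would require ortho-formylation of a guaiacol and a benzylic phosphonate, two to three more steps. Bromide 3 and styrene 6 are each two steps from commercial phenols. The forward coupling must arylate the terminal alkene carbon and give the E isomer.

**Ring A piece, 3 from 2 from 1.** The acyl groups and then the C–Br bond ortho to the phenol are removed, leading back to dihydroconiferyl alcohol 1. In 1 the para position of the phenol is blocked, so bromination has only one favoured site.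

**Ring C piece, 6 from 5 from 4.** The terminal C=C bond (Wittig methylenation) and the O–benzyl bond are cut, leading back to syringaldehyde 4.

## Roads not taken

Alternative 1: The cut is O1–C7a. In the forward sense the potassium alkoxide of the open-chain fluoro alcohol A2 (KHMDS) displaces fluoride para to a formyl group and gives the dihydrobenzofuran aldehyde A1.
- Merits: the bond forms at an sp2 carbon, so neither stereocentre is touched. As a ring closure this is the most certain of the four plans and safer than step 8 of the chosen route. It also needs no new method.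
- Weak points: the whole stereochemical problem is moved into A2, where both C2 and C3 must be correct, because a base-mediated closure cannot repair C2. A2 therefore needs an asymmetric aldol-type construction and a silyl protection. After ring closure the formyl group of A1 still has to be extended by two carbons and reduced, and the silyl and benzyl groups removed. The fluoride is activated by only one para formyl group and is flanked by a methoxy group, and a free aldehyde is exposed to a strong base and an alkoxide.
- Comparison: the chosen plan sets against the safer ring closure that it makes one stereocentre instead of two, carries the side chain at its final oxidation level from the first step, and needs three steps after the key step instead of five or more.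

Alternative 2: The cuts are C3–C3a and O1–C7a. With Pd2(dba)3, P(t-Bu)3 and Cs2CO3, the enolate of β-keto ester A4 is C-arylated at the bromide of A5 and its enol oxygen then displaces the neighbouring triflate, giving the aromatic benzofuran diester A3. The stereocentres come later by asymmetric reduction of the C2=C3 bond.
- Merits: this is the most convergent assembly of the skeleton. All carbons are in place in A3, no intermediate is sensitive to cations, and both esters can be reduced together at the end. In convergence and in the robustness of ring formation it is better than the chosen plan.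
- Weak points: the stereochemistry rests on hydrogenating the tetrasubstituted, aromatic, electron-rich furan double bond of A3, which is a demanding substrate. Syn delivery of hydrogen gives the cis relationship, so C3 would have to be epimerised by base. Under those conditions the ester enolate at C3 can expel the ring A phenoxide (E1cB) and open ring B, which puts the C2 configuration at risk. The domino step also relies on the bromide of A5 reacting before the triflate; otherwise the ring closes with the opposite regiochemistry.
- Comparison: the chosen plan sets against the better convergence that C3 is created directly in a C–C bond-forming step, and that the trans relationship arises by a process that favours it rather than by correcting a cis product.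

Alternative 3: The cuts are C3–C3a and C9–O. Bu3SnH under dry air turns the aryl iodide of the (S)-configured aryl 1-arylallyl ether A7 into an aryl radical, which cyclises 5-exo onto the vinyl group. The primary radical is trapped by O2 and reduced to the alcohol A6.
- Merits: C2 comes from reliable asymmetric carbonyl chemistry. Radical 5-exo closures of such ethers have good precedent for the 2,3-trans outcome, and C9 arrives as the alcohol. In documented relative stereocontrol this road is ahead of the chosen plan.
- Weak points: the aryl–O–C2 bond of A7 must be made by inversion at a carbon that is both benzylic and allylic, with a phenol hindered on both sides. Ionisation, allylic transposition and loss of enantiopurity threaten there and in the storage of A7. Tin is needed in stoichiometric amount. Oxygen trapping competes with hydrogen transfer to the primary radical (which would leave a methyl group on C3 in place of C9–OH) and with reduction or oxygenation of the aryl radical before cyclisation. The ester of A6 still has to be reduced.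
- Comparison: the chosen plan sets against the better stereochemical precedent that it avoids tin and the fragile ether, uses an achiral flat precursor, and corrects C2 thermodynamically at the end. Its price is one step that is new for this substrate class.

Key step: step 6

Assumption: the sense of induction of a confined imino-imidodiphosphoric acid on a 1,2-diaryl alkene cannot be predicted. The antipode that leads to the 5R dioxane 9 is taken to be identified in the first run, both antipodes being available from (R)- or (S)-BINOL.

## Route

Step 1
Reactants: 1 dihydroconiferyl alcohol [4-(3-hydroxypropyl)-2-methoxyphenol]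
Product: 2 2-bromo-4-(3-hydroxypropyl)-6-methoxyphenol
Conditions: NBS (1.0 equiv), MeCN, −20 to 0 °C
Reagents that add atoms: N-bromosuccinimide, O=C1CCC(=O)N1Br
Why: Electrophilic aromatic bromination; the free phenol is the strongest director and its para position is blocked by the chain, so bromine should enter the one free ortho position, and the primary alcohol is inert to NBS in the cold.

Step 2
Reactants: 2 2-bromo-4-(3-hydroxypropyl)-6-methoxyphenol
Product: 3 2-bromo-6-methoxy-4-[3-(pivaloyloxy)propyl]phenyl pivalate
Conditions: PivCl (2.5 equiv), Et3N, DMAP (cat.), CH2Cl2, 0 °C to rt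
Reagents that add atoms: pivaloyl chloride (two equivalents are incorporated), CC(C)(C)C(Cl)=O
Why: DMAP-catalysed acylation of the phenol and the primary alcohol in one operation; the aryl pivalate later makes ring A a poor donor and both esters resist acid and the Heck base.

Step 3
Reactants: 4 syringaldehyde (4-hydroxy-3,5-dimethoxybenzaldehyde)
Product: 5 4-(benzyloxy)-3,5-dimethoxybenzaldehyde
Conditions: BnBr, K2CO3, DMF, 60 °C
Reagents that add atoms: benzyl bromide, BrCc1ccccc1
Why: Williamson ether synthesis on the phenoxide; the acidic para-formyl phenol alkylates cleanly and the benzyl ether keeps the oxygen a donor for the key step.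

Step 4
Reactants: 5 4-(benzyloxy)-3,5-dimethoxybenzaldehyde
Product: 6 2-(benzyloxy)-5-ethenyl-1,3-dimethoxybenzene
Conditions: Ph3PCH3Br, KOtBu, THF, 0 °C to rt
Reagents that add atoms: methyltriphenylphosphonium bromide, C[P+](c1ccccc1)(c1ccccc1)c1ccccc1.[Br-]
Why: Wittig methylenation of an aromatic aldehyde with the unstabilised ylide made in the flask; no stereochemical issue arises at a terminal alkene.

Step 5
Reactants: 3 2-bromo-6-methoxy-4-[3-(pivaloyloxy)propyl]phenyl pivalate; 6 2-(benzyloxy)-5-ethenyl-1,3-dimethoxybenzene
Product: 7 2-[(E)-2-(4-benzyloxy-3,5-dimethoxyphenyl)ethenyl]-6-methoxy-4-[3-(pivaloyloxy)propyl]phenyl pivalate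
Conditions: Pd2(dba)3 (2.5 mol %), [HP(t-Bu)3]BF4 (10 mol %), Cy2NMe, dioxane, 80 °C
Reagents that add atoms: none
Why: Mizoroki–Heck reaction; zerovalent palladium with the bulky electron-rich phosphine inserts into the hindered aryl bromide, the aryl group adds to the terminal alkene carbon in the neutral pathway, and syn β-hydride elimination gives the E-stilbene, while pivalates and the benzyl ether are inert to the amine base.

Step 6
Reactants: 7 2-[(E)-2-(4-benzyloxy-3,5-dimethoxyphenyl)ethenyl]-6-methoxy-4-[3-(pivaloyloxy)propyl]phenyl pivalate; 8 paraformaldehyde (as formaldehyde; this unit becomes C9)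
Product: 9 (4R,5R)-4-(4-benzyloxy-3,5-dimethoxyphenyl)-5-{3-methoxy-2-(pivaloyloxy)-5-[3-(pivaloyloxy)propyl]phenyl}-1,3-dioxane
Conditions: one antipode of a confined imino-imidodiphosphoric acid {[3,3′-Ar2-BINOL]P(=O)–NH–P(=NSO2CF3)[3,3′-Ar2-BINOL], Ar = 3,5-(CF3)2C6H3} (5 mol %), (CH2O)n (4 equiv), cyclohexane–CHCl3, 25 °C
Reagents that add atoms: formaldehyde (the second C1 unit, which becomes the acetal carbon; also from paraformaldehyde 8), C=O
Why: Proposed new method: the acid unzips paraformaldehyde and holds a protonated formaldehyde dimer (formally HOCH2–O–CH2+) as an ion pair in its chiral pocket; the cationic carbon bonds to C3 of the alkene while charge builds at C2, and the hemiacetal oxygen closes on C2 in the same asynchronous event, the proton returning to the catalyst. The closest known reaction type is the asymmetric Prins reaction of styrenes with paraformaldehyde under confined imino-imidodiphosphoric acids, which gives 4-aryl-1,3-dioxanes; a 1,2-diaryl alkene has not been shown. The dioxane ring closes by capture of the developing C2 cation by the chain oxygen, a six-membered closure (6-endo with respect to the alkene) that is suprafacial with C–C bond formation, so the E geometry becomes the 4,5-trans relationship. C5 of the dioxane (C3 of the target) is set by the catalyst, which selects the alkene face for C–C bond formation; C4 (C2 of the target) follows from the syn addition and is expendable because step 8 re-sets it. The regioselectivity needed is secured by the substrate: the para-benzyloxy group of ring C stabilises positive charge at C2, whereas the ortho-pivaloyloxy group makes ring A the poorer donor, so the new carbon goes to C3. Chemoselectivity over hydroxymethylation of the arenes and over formal formation rests on the confined active site and on both hydroxyls being capped as pivalates.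

Step 7
Reactants: 9 (4R,5R)-4-(4-benzyloxy-3,5-dimethoxyphenyl)-5-{3-methoxy-2-(pivaloyloxy)-5-[3-(pivaloyloxy)propyl]phenyl}-1,3-dioxane
Product: 10 2-[(4R,5R)-4-(4-benzyloxy-3,5-dimethoxyphenyl)-1,3-dioxan-5-yl]-4-(3-hydroxypropyl)-6-methoxyphenol
Conditions: LiAlH4, THF, 0 °C to rt; aqueous NaOH work-up
Reagents that add atoms: none
Why: Hydride reduction of both pivalate esters frees the phenol and the primary alcohol; the dioxane, the benzyl ether and both stereocentres are inert to LiAlH4.

Step 8
Reactants: 10 2-[(4R,5R)-4-(4-benzyloxy-3,5-dimethoxyphenyl)-1,3-dioxan-5-yl]-4-(3-hydroxypropyl)-6-methoxyphenol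
Product: 12 3-[(2S,3R)-2-(4-benzyloxy-3,5-dimethoxyphenyl)-3-(hydroxymethyl)-7-methoxy-2,3-dihydro-1-benzofuran-5-yl]propan-1-ol, via hemiformal 11 (not isolated)
Conditions: 2 M aq HCl–THF (1:4), 50 °C
Reagents that add atoms: none
Why: Acid-mediated SN1 cyclisation of the kind used to close 2-aryl-dihydrobenzofurans from benzylic alcohols or ethers bearing an ortho-phenol: protonation of the acetal oxygen on C2 gives the 4-benzyloxy-3,5-dimethoxybenzyl cation, which the ring A phenol captures in a 5-exo closure. The closure is reversible, so C2 should settle trans to the C9 arm (2S) under control of the fixed 3R centre, and hemiformal 11 sheds formaldehyde in the aqueous medium.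

Step 9
Reactants: 12 3-[(2S,3R)-2-(4-benzyloxy-3,5-dimethoxyphenyl)-3-(hydroxymethyl)-7-methoxy-2,3-dihydro-1-benzofuran-5-yl]propan-1-ol
Product: 13 4-[(2S,3R)-3-(hydroxymethyl)-5-(3-hydroxypropyl)-7-methoxy-2,3-dihydro-1-benzofuran-2-yl]-2,6-dimethoxyphenol
Conditions: H2 (1 atm), Pd/C (10 wt %), EtOAc–MeOH, rt
Reagents that add atoms: none
Why: Catalytic hydrogenolysis of the aryl benzyl ether; the exposed O–CH2Ph bond should cleave well before the hindered cyclic benzylic C2–O1 ether, and no stereocentre is involved.

## Compound list

1 | dihydroconiferyl alcohol, 4-(3-hydroxypropyl)-2-methoxyphenol | COc1cc(CCCO)ccc1O | starting material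
2 | 2-bromo-4-(3-hydroxypropyl)-6-methoxyphenol | COc1cc(CCCO)cc(Br)c1O | intermediate
3 | 2-bromo-6-methoxy-4-[3-(pivaloyloxy)propyl]phenyl pivalate | COc1cc(CCCOC(=O)C(C)(C)C)cc(Br)c1OC(=O)C(C)(C)C | intermediate
4 | syringaldehyde, 4-hydroxy-3,5-dimethoxybenzaldehyde | COc1cc(C=O)cc(OC)c1O | starting material
5 | 4-(benzyloxy)-3,5-dimethoxybenzaldehyde | COc1cc(C=O)cc(OC)c1OCc1ccccc1 | intermediate
6 | 2-(benzyloxy)-5-ethenyl-1,3-dimethoxybenzene | COc1cc(C=C)cc(OC)c1OCc1ccccc1 | intermediate
7 | 2-[(E)-2-(4-benzyloxy-3,5-dimethoxyphenyl)ethenyl]-6-methoxy-4-[3-(pivaloyloxy)propyl]phenyl pivalate | COc1cc(/C=C/c2cc(CCCOC(=O)C(C)(C)C)cc(OC)c2OC(=O)C(C)(C)C)cc(OC)c1OCc1ccccc1 | intermediate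
8 | paraformaldehyde (used as formaldehyde; two units enter 9) | C=O | starting material
9 | (4R,5R)-4-(4-benzyloxy-3,5-dimethoxyphenyl)-5-{3-methoxy-2-(pivaloyloxy)-5-[3-(pivaloyloxy)propyl]phenyl}-1,3-dioxane | COc1cc([C@@H]2OCOC[C@H]2c2cc(CCCOC(=O)C(C)(C)C)cc(OC)c2OC(=O)C(C)(C)C)cc(OC)c1OCc1ccccc1 | intermediate
10 | 2-[(4R,5R)-4-(4-benzyloxy-3,5-dimethoxyphenyl)-1,3-dioxan-5-yl]-4-(3-hydroxypropyl)-6-methoxyphenol | COc1cc([C@@H]2OCOC[C@H]2c2cc(CCCO)cc(OC)c2O)cc(OC)c1OCc1ccccc1 | intermediate
11 | {[(2S,3R)-2-(4-benzyloxy-3,5-dimethoxyphenyl)-5-(3-hydroxypropyl)-7-methoxy-2,3-dihydro-1-benzofuran-3-yl]methoxy}methanol (hemiformal, not isolated) | COc1cc([C@H]2Oc3c(OC)cc(CCCO)cc3[C@@H]2COCO)cc(OC)c1OCc1ccccc1 | intermediate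
12 | 3-[(2S,3R)-2-(4-benzyloxy-3,5-dimethoxyphenyl)-3-(hydroxymethyl)-7-methoxy-2,3-dihydro-1-benzofuran-5-yl]propan-1-ol | COc1cc([C@H]2Oc3c(OC)cc(CCCO)cc3[C@@H]2CO)cc(OC)c1OCc1ccccc1 | intermediate
13 | 4-[(2S,3R)-3-(hydroxymethyl)-5-(3-hydroxypropyl)-7-methoxy-2,3-dihydro-1-benzofuran-2-yl]-2,6-dimethoxyphenol | COc1cc([C@H]2Oc3c(OC)cc(CCCO)cc3[C@@H]2CO)cc(OC)c1O | target

## Step count and risks

Total: 9 steps. Longest linear sequence: 7 steps (steps 1, 2, 5, 6, 7, 8, 9 from 1; equally steps 3, 4, 5, 6, 7, 8, 9 from 4).

**Step 6 (key step, proposed new method).**
- What may go wrong: a 1,2-disubstituted, ortho-substituted stilbene may react too slowly inside the confined acid. If the addition becomes stepwise through a free cation, or if the ester carbonyl on ring A assists charge at C3, the regioselectivity or the facial selectivity could erode. Electrophilic hydroxymethylation of the electron-rich rings could compete. The more acidic imidodiphosphorimidate congeners are a reserve in conditions only.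
- Fallback (known chemistry, from 3 and 5, rejoining at 12): Palladium-catalysed coupling of 3 with the Reformatsky reagent of tert-butyl bromoacetate (Pd(dba)2, P(t-Bu)3, THF) would give tert-butyl 2-{3-methoxy-2-(pivaloyloxy)-5-[3-(pivaloyloxy)propyl]phenyl}acetate F1. TFA in CH2Cl2 would free the arylacetic acid F2. Its mixed anhydride (PivCl, Et3N), treated with (S)-4-benzyloxazolidin-2-one and LiCl, would give the N-acyl oxazolidinone F3. The Bu2BOTf/i-Pr2NEt boron enolate of F3 and aldehyde 5 would give the Evans syn aldol adduct F4; the auxiliary fixes the α-carbon in the sense that becomes 3R. LiBH4 in THF–MeOH, followed by LiAlH4 if the alkyl pivalate lags, would remove the auxiliary and both pivalates and give the (1S,2R)-tetraol F5. The acid of step 8 would then close ring B to 12 with loss of water only, the carbinol carbon being re-set trans as in the main route.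

**Step 8.**
- What may go wrong: loss of the C3 proton from the C2 cation would destroy the only controlling stereocentre. Attack of released formaldehyde or of a hemiformal-derived oxocarbenium ion on the electron-rich rings is possible. Closure under kinetic rather than equilibrating conditions could give incomplete trans selectivity.
- Fallback (from 10, rejoining at 12): the two events are separated. Excess TMSOTf and 2,2′-bipyridyl in CH2Cl2 at 0 °C, then water and K2CO3/MeOH to free the silylated hydroxyls, would cleave the methylene acetal at its O–CH2 bonds and leave the benzylic C–O bond intact. This would give the (1R,2R)-tetraol F6. Brief acid treatment (TFA, CH2Cl2, 0 °C) would then close F6 to 12 by dehydration, with no formaldehyde present during the cationic step.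

**Step 5.**
- What may go wrong: arylation at the internal alkene carbon of the electron-rich styrene, slow oxidative addition at the hindered electron-rich bromide, or polymerisation of the styrene at the reaction temperature.
- Fallback (from 6, rejoining at 7): cross-metathesis of 6 with vinylboronic acid pinacol ester (second-generation Grubbs catalyst, CH2Cl2, 40 °C) would give 2-[(E)-2-(4-benzyloxy-3,5-dimethoxyphenyl)ethenyl]-4,4,5,5-tetramethyl-1,3,2-dioxaborolane F7. Suzuki–Miyaura coupling of F7 with bromide 3 (Pd(dppf)Cl2, CsF, dioxane, 80 °C) fixes the position of the new bond through the boronate and would return to 7.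

**Step 9.**
- What may go wrong: over-reduction, that is, hydrogenolytic opening of the benzylic C2–O1 bond of ring B after the benzyl ether is gone.
- Fallback (from 12, rejoining at 13): the benzyl group would be removed without any reductant by Lewis-acid cleavage with a cation scavenger (BCl3, pentamethylbenzene, CH2Cl2, −78 °C). A reversible ionisation of C2–O1 under these conditions would reclose to the trans isomer. No new compound arises.

## Further compounds

F1 | step 6 | tert-butyl 2-{3-methoxy-2-(pivaloyloxy)-5-[3-(pivaloyloxy)propyl]phenyl}acetate | COc1cc(CCCOC(=O)C(C)(C)C)cc(CC(=O)OC(C)(C)C)c1OC(=O)C(C)(C)C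
F2 | step 6 | 2-{3-methoxy-2-(pivaloyloxy)-5-[3-(pivaloyloxy)propyl]phenyl}acetic acid | COc1cc(CCCOC(=O)C(C)(C)C)cc(CC(=O)O)c1OC(=O)C(C)(C)C
F3 | step 6 | (S)-4-benzyl-3-(2-{3-methoxy-2-(pivaloyloxy)-5-[3-(pivaloyloxy)propyl]phenyl}acetyl)oxazolidin-2-one | COc1cc(CCCOC(=O)C(C)(C)C)cc(CC(=O)N2C(=O)OC[C@@H]2Cc2ccccc2)c1OC(=O)C(C)(C)C
F4 | step 6 | (S)-4-benzyl-3-[(2S,3S)-3-(4-benzyloxy-3,5-dimethoxyphenyl)-3-hydroxy-2-{3-methoxy-2-(pivaloyloxy)-5-[3-(pivaloyloxy)propyl]phenyl}propanoyl]oxazolidin-2-one | COc1cc([C@@H](O)[C@@H](C(=O)N2C(=O)OC[C@@H]2Cc2ccccc2)c2cc(CCCOC(=O)C(C)(C)C)cc(OC)c2OC(=O)C(C)(C)C)cc(OC)c1OCc1ccccc1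
F5 | step 6 | (1S,2R)-1-(4-benzyloxy-3,5-dimethoxyphenyl)-2-[2-hydroxy-5-(3-hydroxypropyl)-3-methoxyphenyl]propane-1,3-diol | COc1cc([C@@H](O)[C@@H](CO)c2cc(CCCO)cc(OC)c2O)cc(OC)c1OCc1ccccc1
F6 | step 8 | (1R,2R)-1-(4-benzyloxy-3,5-dimethoxyphenyl)-2-[2-hydroxy-5-(3-hydroxypropyl)-3-methoxyphenyl]propane-1,3-diol | COc1cc([C@H](O)[C@@H](CO)c2cc(CCCO)cc(OC)c2O)cc(OC)c1OCc1ccccc1
F7 | step 5 | 2-[(E)-2-(4-benzyloxy-3,5-dimethoxyphenyl)ethenyl]-4,4,5,5-tetramethyl-1,3,2-dioxaborolane | COc1cc(/C=C/B2OC(C)(C)C(C)(C)O2)cc(OC)c1OCc1ccccc1
F0 | step 9 | none | none
A1 | alternative 1 | (2S,3R)-2-(4-benzyloxy-3,5-dimethoxyphenyl)-3-(tert-butyldimethylsilyloxymethyl)-7-methoxy-2,3-dihydrobenzofuran-5-carbaldehyde | COc1cc([C@H]2Oc3c(OC)cc(C=O)cc3[C@@H]2CO[Si](C)(C)C(C)(C)C)cc(OC)c1OCc1ccccc1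
A2 | alternative 1 | 3-[(1S,2R)-1-(4-benzyloxy-3,5-dimethoxyphenyl)-3-(tert-butyldimethylsilyloxy)-1-hydroxypropan-2-yl]-4-fluoro-5-methoxybenzaldehyde | COc1cc([C@@H](O)[C@@H](CO[Si](C)(C)C(C)(C)C)c2cc(C=O)cc(OC)c2F)cc(OC)c1OCc1ccccc1
A3 | alternative 2 | methyl 2-(4-benzyloxy-3,5-dimethoxyphenyl)-7-methoxy-5-(3-methoxy-3-oxopropyl)benzofuran-3-carboxylate | COC(=O)CCc1cc(OC)c2oc(-c3cc(OC)c(OCc4ccccc4)c(OC)c3)c(C(=O)OC)c2c1
A4 | alternative 2 | methyl 3-(4-benzyloxy-3,5-dimethoxyphenyl)-3-oxopropanoate | COC(=O)CC(=O)c1cc(OC)c(OCc2ccccc2)c(OC)c1
A5 | alternative 2 | methyl 3-[3-bromo-5-methoxy-4-(trifluoromethylsulfonyloxy)phenyl]propanoate | COC(=O)CCc1cc(Br)c(OS(=O)(=O)C(F)(F)F)c(OC)c1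
A6 | alternative 3 | methyl 3-[(2S,3R)-2-(4-benzyloxy-3,5-dimethoxyphenyl)-3-(hydroxymethyl)-7-methoxy-2,3-dihydrobenzofuran-5-yl]propanoate | COc1cc([C@H]2Oc3c(OC)cc(CCC(=O)OC)cc3[C@@H]2CO)cc(OC)c1OCc1ccccc1
A7 | alternative 3 | methyl 3-{4-[(1S)-1-(4-benzyloxy-3,5-dimethoxyphenyl)prop-2-enyloxy]-3-iodo-5-methoxyphenyl}propanoate | COc1cc([C@H](C=C)Oc2c(OC)cc(CCC(=O)OC)cc2I)cc(OC)c1OCc1ccccc1
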